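## Structural features

Stenosporic acid is a para-depside built from two benzene rings and has no stereocentre. Ring A is a 2-hydroxy-4-methoxy-6-propylbenzoyl unit and ring B is a 2'-hydroxy-6'-pentylbenzoic acid; they are joined by an aryl ester from the ring A carboxyl carbon to O4' of ring B. In each ring the carboxyl-bearing carbon (C1 or C1') is flanked by an oxygen (C2, C2') and an alkyl chain (C6, C6'), with a second oxygen para to the carboxyl. The depside ester is an activated aryl ester that hydroxide or alkoxide cleaves, the ring B 2,4-dioxygenated benzoic acid decarboxylates on heating or in acid, and both rings are electron-rich enough to over-react with electrophiles. The real difficulty is therefore regiochemical: placing the contiguous C6'-pentyl, C1'-carboxyl and C2'-oxygen without isomers, telling O4' from O2' (and O4 from O2), and freeing the acid and phenols at the end without hydrolysis. The key step uses the adjacency of C1' and C6' with O2' next to C1': an aryne across C1'–C6', polarised by the C2' oxygen, accepts pentyl at C6' and carboxyl at C1'.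

## Logic of the disconnections

20 ⇒ 19. Only two O–CH2Ph bonds are cut, the benzyl ester on the ring B carboxyl and the benzyl ether on O2 of ring A. Benzyl is chosen because hydrogenolysis is neutral and leaves the depside ester and the decarboxylation-prone acid alone. The gain is that every other bond of the target is already present in 19. The demand is that the forward step removes both groups in one operation without touching the aryl ester.

19 ⇒ 17 + 11. The depside C(=O)–O4' bond is cut, which divides the molecule into its two rings and makes the route convergent. The forward step must acylate O4' and not O2' of 11 and must activate a benzoic acid with two ortho substituents. The hydrogen bond from O2'–H to the ester carbonyl of 11 provides the first, and activation of 17 as 18 the second.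

11 ⇒ 10 ⇒ 9. The ester O–benzyl bond of 11 and then the two ether O–benzyl bonds of 9 are cut. This is a protecting-group adjustment: the key step needs both oxygens masked, whereas the coupling needs O4' free and the carboxyl masked. The forward steps must alkylate the carboxylate and not the phenols, and must handle 10 without decarboxylation.

9 ⇒ 3 + 4 + 5 (through 8, 7 and 6). The C6'–pentyl and C1'–carboxyl bonds are cut together. This reduces a 1,2,3,5-tetrasubstituted benzoic acid to a symmetrical phloroglucinol diether carrying an iodide and a triflate on neighbouring carbons. The iodine-bearing carbon of 3 becomes C1' and the triflate-bearing carbon becomes C6'. The forward step must add the pentyl group at the aryne carbon remote from the flanking benzyloxy group, and 8 must survive until 5 is admitted.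

3 ⇒ 2 ⇒ 1. The O–S bond of the triflate and the C–I bond are cut, leading to commercial 1. The two benzyl ethers are kept identical on purpose: the symmetry makes both positions ortho to the hydroxyl of 1 the same, so only ortho-versus-para selectivity remains. The forward iodination must stop at one iodine and avoid the position between the two benzyloxy groups.

17 ⇒ 16 ⇒ 15 ⇒ 14 ⇒ 12 (through 13). Going backwards, the acid is taken to the aldehyde, the O2–benzyl and O4–methyl bonds are cut, and finally the C1–CHO bond. The formyl group serves twice: it chelates O2–H so that O4 can be methylated selectively, and it is the latent carboxyl. The forward formylation must occur next to the propyl group and not between the two hydroxyls of 12.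

## Other disconnections considered

Alternative 1: The C1–C6 bond of ring A is cut, so that ring A arises by aldol folding of a triketo ester chain already attached to O4'. The forward key step would cyclise benzyl 2-hydroxy-6-pentyl-4-[(3,5,7-trioxodecanoyl)oxy]benzoate A2 under mild base and then acid to benzyl 4-[(2,4-dihydroxy-6-propylbenzoyl)oxy]-2-hydroxy-6-pentylbenzoate A1.
- In its favour: the hindered aryl ester is never formed by coupling, since ring A grows on the ester. On this point the alternative is better than the chosen plan. The conditions are mild and metal-free.
- Against it: A2 is an aryl β-keto ester and so an activated acyl donor. It can lose the ring B phenoxide or close through oxygen to a pyrone instead of through carbon. A1 carries a free O4–H that still needs selective methylation in the presence of two chelated phenols. A2 must first be assembled from 11 and a masked triketo acid.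
- Comparison: the alternative does nothing for ring B, so 11 must still be made. Its ring A sequence is unlikely to be shorter than the four steps from 12 plus one coupling used here. Mechanistically the chosen plan relies on a polarised aryne and a chelation-controlled acylation, both well-defined, where the alternative relies on controlling the folding mode of a polyketone.

Alternative 2: The C1'–C6' and C2'–C3' bonds of ring B are cut. The forward key step would be conjugate addition of dibenzyl malonate A4 to (E)-non-3-en-2-one A5, followed by Claisen-type ring closure to benzyl 2-hydroxy-4-oxo-6-pentylcyclohex-2-ene-1-carboxylate A3. A3 would be O-acylated with 17 and aromatised afterwards.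
- In its favour: A4 and A5 are cheap, no cryogenic organometallic chemistry is needed, and the ring is formed with the benzyl ester already in place. The hydrogenolysis and re-esterification of steps 4 and 5 would disappear, which makes the alternative better on protecting-group economy. Regiochemistry is fixed by the acyclic partners A4 and A5, which is equal to the chosen plan.
- Against it: the two enol oxygens of A3 must be told apart. The enol ester of a cyclic 1,3-dione is itself an acyl donor prone to O-to-C acyl shift. Dehydrogenation by halogenation and elimination would be run in the presence of the electron-rich ring A and a labile ester. A3 is a β-keto ester that can decarboxylate.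
- Comparison: if A3 were aromatised before acylation, 11 would be reached in about two steps from A4 and A5, against five steps from 1 in the chosen plan, a clear advantage in step count. The chosen plan offers unambiguous placement of every substituent and avoids an oxidation late in the sequence.

Alternative 3: The C1–C2 and C5–C6 bonds of ring A are cut. The forward key step would be cycloaddition of the Brassard diene [(1,3-dimethoxybuta-1,3-dien-1-yl)oxy]trimethylsilane A8 to benzyl 2-(benzyloxy)-4-(hex-2-ynoyloxy)-6-pentylbenzoate A7. Loss of one methoxy group and of the silyl group on work-up would aromatise the new ring and give benzyl 2-(benzyloxy)-4-[(2-hydroxy-4-methoxy-6-propylbenzoyl)oxy]-6-pentylbenzoate A6. A6 differs from 19 only in carrying its benzyl ether on O2' and not on O2, so a single hydrogenolysis of A6 would complete the synthesis.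
- In its favour: the diene A8 delivers O2–H and O4–Me already differentiated, so no selective methylation or benzyl protection of ring A is needed. The ester is made from an unhindered alkynoic acid. On both points the alternative is better than the chosen plan.
- Against it: A7 needs a ring B phenol with O2' benzylated and O4' free, a differentiation that 11 does not provide. A β-alkyl ynoate is only a moderate dienophile, so heating is likely, and the aryl ynoate is also a Michael acceptor and an activated ester. A8 is moisture-sensitive, and the orientation of addition rests on polarisation alone.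
- Comparison: ring A would be built in one step from A7, against four steps plus a coupling here. The saving is offset by the longer route to the ring B partner, so overall step economy is roughly equal. The chosen plan keeps the fragile depside ester out of any thermal step.

Key step: step 3

Remark on the chemistry: primed locants refer to ring B (pentyl ring), unprimed locants to ring A (propyl ring). Pentylmagnesium bromide 4 is taken as the commercial ethereal solution.

## Route

Step 1
Reactants: 1 3,5-bis(benzyloxy)phenol
Product: 2 3,5-bis(benzyloxy)-2-iodophenol
Conditions: I2 (1.0 equiv), NaHCO3, THF/H2O, 0 °C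
Reagents that add atoms: iodine, II
Why: Electrophilic aromatic iodination of the phenoxide; the two positions ortho to the hydroxyl are equivalent by symmetry and less hindered than C4 between the two benzyloxy groups, and one equivalent of iodine at 0 °C under hydrogencarbonate buffering should hold the reaction at the mono-iodide.

Step 2
Reactants: 2 3,5-bis(benzyloxy)-2-iodophenol
Product: 3 3,5-bis(benzyloxy)-2-iodophenyl trifluoromethanesulfonate
Conditions: PhNTf2, Et3N, DMAP (cat.), CH2Cl2, 0 °C → rt
Reagents that add atoms: N-phenylbis(trifluoromethanesulfonimide), O=S(=O)(N(c1ccccc1)S(=O)(=O)C(F)(F)F)C(F)(F)F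
Why: O-Sulfonylation of the phenoxide by triflyl transfer from the bench-stable triflimide, chosen over triflic anhydride on safety grounds; the aryl iodide and the benzyl ethers are inert to these mild basic conditions.

Step 3
Reactants: 3 3,5-bis(benzyloxy)-2-iodophenyl trifluoromethanesulfonate; 4 pentylmagnesium bromide; 5 carbon dioxide
Product: 9 2,4-bis(benzyloxy)-6-pentylbenzoic acid, via magnesiated aryl triflate 6 (not isolated), via 3,5-bis(benzyloxy)benzyne 7 (not isolated), via 2,4-bis(benzyloxy)-6-pentylphenylmagnesium bromide 8 (not isolated)
Conditions: 3 added slowly to 4 (3.5 equiv), THF, −78 → 0 °C; then CO2 (g), −40 °C → rt; aq. HCl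
Reagents that add atoms: pentylmagnesium bromide (compound 4), CCCCC[Mg]Br; carbon dioxide (compound 5), O=C=O
Why: The first equivalent of 4 performs iodine–magnesium exchange at the iodine-bearing carbon (the future C1'), and the resulting 6 expels MgBr(OTf) from the neighbouring carbon to give aryne 7. A second equivalent of 4 carbomagnesiates the strained triple bond, placing pentyl on C6' and magnesium on C1', and arylmagnesium 8 is then carboxylated by 5 at C1'; acidic work-up frees the acid. The closest known reaction type is aryne generation from ortho-iodoaryl sulfonates by halogen–magnesium exchange, combined with the tandem Grignard addition and electrophile quench that is well known for 3-alkoxybenzynes. No ring is closed and no stereocentre is created. The selectivity needed is the site of pentyl addition: the C2' benzyloxy group beside the triple bond withdraws inductively, which distorts 7 so that C6' is the more electrophilic terminus and puts the developing carbanion at C1' next to oxygen, where induction and O–Mg coordination stabilise it; the 4'-benzyloxy group, para to C1' and meta to C6', opposes this only weakly. Using 4 as both exchange reagent and nucleophile keeps a single carbon nucleophile in the flask, and adding 3 to an excess of 4 should keep the aryne from being intercepted by 6 or 8. The benzyl ethers tolerate the Grignard reagent, and the hindered 8 should still react with the small electrophile 5.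

Step 4
Reactants: 9 2,4-bis(benzyloxy)-6-pentylbenzoic acid
Product: 10 2,4-dihydroxy-6-pentylbenzoic acid (olivetolic acid)
Conditions: H2 (1 atm), 10% Pd/C, EtOAc, rt
Reagents that add atoms: none
Why: Hydrogenolysis of the two aryl benzyl ethers over Pd/C; the neutral medium and room temperature, with evaporation below 30 °C, should keep the decarboxylation-prone dihydroxybenzoic acid intact.

Step 5
Reactants: 10 2,4-dihydroxy-6-pentylbenzoic acid
Product: 11 benzyl 2,4-dihydroxy-6-pentylbenzoate
Conditions: BnBr (1.05 equiv), KHCO3, DMF, rt
Reagents that add atoms: benzyl bromide, BrCc1ccccc1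
Why: SN2 O-alkylation of the carboxylate; hydrogencarbonate deprotonates only the carboxylic acid, so the two phenols stay protonated and the benzyl group should go to the carboxyl oxygen alone.

Step 6
Reactants: 12 5-propylresorcinol
Product: 14 2,4-dihydroxy-6-propylbenzaldehyde, via aryl dimethyliminium chloride 13 (not isolated)
Conditions: POCl3, DMF, 0 °C → rt; then H2O, NaOAc, 50 °C
Reagents that add atoms: N,N-dimethylformamide, CN(C)C=O; water, O
Why: Vilsmeier–Haack formylation: the chloroiminium electrophile attacks para to one hydroxyl and ortho to the other (next to the propyl group), the usual site for 5-alkylresorcinols, and aqueous hydrolysis of iminium 13 and of any aryl formate releases the aldehyde.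

Step 7
Reactants: 14 2,4-dihydroxy-6-propylbenzaldehyde
Product: 15 2-hydroxy-4-methoxy-6-propylbenzaldehyde
Conditions: MeI (1.05 equiv), K2CO3 (1.0 equiv), acetone, rt
Reagents that add atoms: iodomethane, CI
Why: Williamson etherification with one equivalent of base: the 2-hydroxyl is held in a hydrogen bond to the formyl oxygen, whereas the 4-hydroxyl para to the formyl group is more acidic and more accessible, so mono-methylation at O4 is expected.

Step 8
Reactants: 15 2-hydroxy-4-methoxy-6-propylbenzaldehyde
Product: 16 2-(benzyloxy)-4-methoxy-6-propylbenzaldehyde
Conditions: BnBr, K2CO3, DMF, 60 °C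
Reagents that add atoms: benzyl bromide, BrCc1ccccc1
Why: Williamson etherification of the remaining chelated phenol under more forcing conditions; the benzyl ether masks O2 during the later acylation and leaves in the final hydrogenolysis.

Step 9
Reactants: 16 2-(benzyloxy)-4-methoxy-6-propylbenzaldehyde
Product: 17 2-(benzyloxy)-4-methoxy-6-propylbenzoic acid
Conditions: NaClO2, NaH2PO4, 2-methylbut-2-ene, t-BuOH/H2O, rt
Reagents that add atoms: sodium chlorite, [Na+].[O-]Cl=O
Why: Pinnick oxidation of the hindered aryl aldehyde through its chlorous acid adduct; 2-methylbut-2-ene removes hypochlorous acid and so protects the electron-rich ring from chlorination, and the benzyl and methyl ethers are untouched.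

Step 10
Reactants: 17 2-(benzyloxy)-4-methoxy-6-propylbenzoic acid; 11 benzyl 2,4-dihydroxy-6-pentylbenzoate
Product: 19 benzyl 4-{[2-(benzyloxy)-4-methoxy-6-propylbenzoyl]oxy}-2-hydroxy-6-pentylbenzoate, via mixed trifluoroacetic anhydride 18 (not isolated)
Conditions: TFAA, toluene, rt
Reagents that add atoms: none
Why: Ester formation through mixed anhydride 18, an acylium-like donor that overcomes the two ortho substituents of the acid; of the two phenols of 11 only O4' is free, since O2'–H is hydrogen-bonded to the ester carbonyl, so acylation at O4' is expected, as in the classical depside condensation of benzyl dihydroxybenzoates.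

Step 11
Reactants: 19 benzyl 4-{[2-(benzyloxy)-4-methoxy-6-propylbenzoyl]oxy}-2-hydroxy-6-pentylbenzoate
Product: 20 stenosporic acid, 2-hydroxy-4-[(2-hydroxy-4-methoxy-6-propylbenzoyl)oxy]-6-pentylbenzoic acid
Conditions: H2 (1 atm), 10% Pd/C, EtOAc, rt
Reagents that add atoms: none
Why: Hydrogenolysis removes the benzyl ester and the benzyl ether in one operation; the depside aryl ester has no benzylic C–O bond and is inert to H2 over Pd/C, and the neutral conditions avoid hydrolysis and decarboxylation.

## Compound list

1 | 3,5-bis(benzyloxy)phenol | Oc1cc(OCc2ccccc2)cc(OCc2ccccc2)c1 | starting material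
2 | 3,5-bis(benzyloxy)-2-iodophenol | Oc1cc(OCc2ccccc2)cc(OCc2ccccc2)c1I | intermediate
3 | 3,5-bis(benzyloxy)-2-iodophenyl trifluoromethanesulfonate | O=S(=O)(Oc1cc(OCc2ccccc2)cc(OCc2ccccc2)c1I)C(F)(F)F | intermediate
4 | pentylmagnesium bromide | CCCCC[Mg]Br | starting material
5 | carbon dioxide | O=C=O | starting material
6 | 2,4-bis(benzyloxy)-6-{[(trifluoromethyl)sulfonyl]oxy}phenylmagnesium bromide | O=S(=O)(Oc1cc(OCc2ccccc2)cc(OCc2ccccc2)c1[Mg]Br)C(F)(F)F | intermediate
7 | 3,5-bis(benzyloxy)benzyne | C1#CC(OCc2ccccc2)=CC(OCc2ccccc2)=C1 | intermediate
8 | 2,4-bis(benzyloxy)-6-pentylphenylmagnesium bromide | CCCCCc1cc(OCc2ccccc2)cc(OCc2ccccc2)c1[Mg]Br | intermediate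
9 | 2,4-bis(benzyloxy)-6-pentylbenzoic acid | CCCCCc1cc(OCc2ccccc2)cc(OCc2ccccc2)c1C(=O)O | intermediate
10 | 2,4-dihydroxy-6-pentylbenzoic acid | CCCCCc1cc(O)cc(O)c1C(=O)O | intermediate
11 | benzyl 2,4-dihydroxy-6-pentylbenzoate | CCCCCc1cc(O)cc(O)c1C(=O)OCc1ccccc1 | intermediate
12 | 5-propylresorcinol | CCCc1cc(O)cc(O)c1 | starting material
13 | [(2,4-dihydroxy-6-propylphenyl)methylidene]dimethylazanium chloride | CCCc1cc(O)cc(O)c1C=[N+](C)C.[Cl-] | intermediate
14 | 2,4-dihydroxy-6-propylbenzaldehyde | CCCc1cc(O)cc(O)c1C=O | intermediate
15 | 2-hydroxy-4-methoxy-6-propylbenzaldehyde | CCCc1cc(OC)cc(O)c1C=O | intermediate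
16 | 2-(benzyloxy)-4-methoxy-6-propylbenzaldehyde | CCCc1cc(OC)cc(OCc2ccccc2)c1C=O | intermediate
17 | 2-(benzyloxy)-4-methoxy-6-propylbenzoic acid | CCCc1cc(OC)cc(OCc2ccccc2)c1C(=O)O | intermediate
18 | 2-(benzyloxy)-4-methoxy-6-propylbenzoic trifluoroacetic anhydride | CCCc1cc(OC)cc(OCc2ccccc2)c1C(=O)OC(=O)C(F)(F)F | intermediate
19 | benzyl 4-{[2-(benzyloxy)-4-methoxy-6-propylbenzoyl]oxy}-2-hydroxy-6-pentylbenzoate | CCCCCc1cc(OC(=O)c2c(OCc3ccccc3)cc(OC)cc2CCC)cc(O)c1C(=O)OCc1ccccc1 | intermediate
20 | stenosporic acid, 2-hydroxy-4-[(2-hydroxy-4-methoxy-6-propylbenzoyl)oxy]-6-pentylbenzoic acid | CCCCCc1cc(OC(=O)c2c(O)cc(OC)cc2CCC)cc(O)c1C(=O)O | target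

## Step count and least certain steps

Total step count: 11. Longest linear sequence: 7 steps (steps 1, 2, 3, 4, 5, 10 and 11, from 1). The ring A branch is 4 steps (steps 6 to 9, from 12) and joins at step 10.

Step 3 (key step). Several processes could erode it:
- attack of 4 at the sulfonyl sulfur in place of iodine–magnesium exchange, which would return the phenoxide;
- interception of the aryne by arylmagnesium species, leading to biaryl formation;
- loss of regiocontrol in the pentyl addition through the opposing pull of the 4'-oxygen;
- protonation of the arylmagnesium before carboxylation.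

The fallback forms the same two bonds one at a time by cross-coupling, with no aryne. It sets out from 3. Palladium-catalysed benzyloxycarbonylation at the C–I bond (Pd(PPh3)2Cl2, CO 1 atm, BnOH, Et3N, DMF, 70 °C; zerovalent palladium inserts into C–I before C–OTf) should give benzyl 2,4-bis(benzyloxy)-6-{[(trifluoromethyl)sulfonyl]oxy}benzoate F1. Negishi coupling of the triflate with C5H11ZnBr (Pd(dppf)Cl2, THF, 50 °C) should give benzyl 2,4-bis(benzyloxy)-6-pentylbenzoate F2. Hydrogenolysis (H2, Pd/C, EtOAc) removes all three benzyl groups and comes back to the route at 10. Regiochemistry is then fixed by the positions of iodine and triflate in 3.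

Step 1. Iodination could stray to C4 between the two benzyloxy groups, or occur twice, because all three open positions are activated by three oxygens. The fallback replaces electrophilic substitution by directed metalation and sets out from 1. Carbamoylation (Et2NCOCl, K2CO3, MeCN, reflux) gives 3,5-bis(benzyloxy)phenyl diethylcarbamate F3. Carbamate-directed ortho-lithiation at the position flanked by the carbamate and a benzyloxy group (s-BuLi, TMEDA, THF, −78 °C), followed by iodine quench, gives 3,5-bis(benzyloxy)-2-iodophenyl diethylcarbamate F4. Carbamate hydrolysis (NaOH, EtOH, reflux) comes back to the route at 2.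

Step 10. In the strongly acidic medium the acylium-like donor could acylate the electron-rich ring carbons of 11 in Friedel–Crafts fashion. The ortho benzyl ether of the acid component could be lost, or conversion could stall because of the doubly ortho-substituted carbonyl. The fallback moves to a preformed acyl chloride and phenoxide acylation under base, and sets out from 17. Oxalyl chloride with catalytic DMF in CH2Cl2 gives 2-(benzyloxy)-4-methoxy-6-propylbenzoyl chloride F5. F5 is added to 11 with K2CO3 in acetone at room temperature, where the more acidic, unchelated O4'–H is deprotonated preferentially. This comes back to the route at 19.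

Step 6. Formylation could occur between the two hydroxyls, or twice, and O-formylation could consume material, since the free resorcinol is very reactive. The fallback uses the dimethyl ether, where the position between the two methoxy groups is shielded, and then a chelation-directed demethylation; it sets out from 12. Exhaustive methylation (MeI, K2CO3, acetone, reflux) gives 1,3-dimethoxy-5-propylbenzene F6. Vilsmeier–Haack formylation (POCl3, DMF, 80 °C) gives 2,4-dimethoxy-6-propylbenzaldehyde F7. BCl3 in CH2Cl2 (−78 → 0 °C) cleaves only the methoxy group ortho to the formyl group and comes back to the route at 15, replacing steps 6 and 7.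

## Further compounds

F1 | step 3 | benzyl 2,4-bis(benzyloxy)-6-{[(trifluoromethyl)sulfonyl]oxy}benzoate | O=C(OCc1ccccc1)c1c(OCc2ccccc2)cc(OCc2ccccc2)cc1OS(=O)(=O)C(F)(F)F
F2 | step 3 | benzyl 2,4-bis(benzyloxy)-6-pentylbenzoate | CCCCCc1cc(OCc2ccccc2)cc(OCc2ccccc2)c1C(=O)OCc1ccccc1
F3 | step 1 | 3,5-bis(benzyloxy)phenyl diethylcarbamate | CCN(CC)C(=O)Oc1cc(OCc2ccccc2)cc(OCc2ccccc2)c1
F4 | step 1 | 3,5-bis(benzyloxy)-2-iodophenyl diethylcarbamate | CCN(CC)C(=O)Oc1cc(OCc2ccccc2)cc(OCc2ccccc2)c1I
F5 | step 10 | 2-(benzyloxy)-4-methoxy-6-propylbenzoyl chloride | CCCc1cc(OC)cc(OCc2ccccc2)c1C(Cl)=O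
F6 | step 6 | 1,3-dimethoxy-5-propylbenzene | CCCc1cc(OC)cc(OC)c1
F7 | step 6 | 2,4-dimethoxy-6-propylbenzaldehyde | CCCc1cc(OC)cc(OC)c1C=O
A1 | alternative 1 | benzyl 4-[(2,4-dihydroxy-6-propylbenzoyl)oxy]-2-hydroxy-6-pentylbenzoate | CCCc1cc(O)cc(O)c1C(=O)Oc1cc(O)c(C(=O)OCc2ccccc2)c(CCCCC)c1
A2 | alternative 1 | benzyl 2-hydroxy-6-pentyl-4-[(3,5,7-trioxodecanoyl)oxy]benzoate | CCCC(=O)CC(=O)CC(=O)CC(=O)Oc1cc(O)c(C(=O)OCc2ccccc2)c(CCCCC)c1
A3 | alternative 2 | benzyl 2-hydroxy-4-oxo-6-pentylcyclohex-2-ene-1-carboxylate | CCCCCC1CC(=O)C=C(O)C1C(=O)OCc1ccccc1
A4 | alternative 2 | dibenzyl malonate | O=C(CC(=O)OCc1ccccc1)OCc1ccccc1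
A5 | alternative 2 | (E)-non-3-en-2-one | CCCCC/C=C/C(C)=O
A6 | alternative 3 | benzyl 2-(benzyloxy)-4-[(2-hydroxy-4-methoxy-6-propylbenzoyl)oxy]-6-pentylbenzoate | CCCc1cc(OC)cc(O)c1C(=O)Oc1cc(CCCCC)c(C(=O)OCc2ccccc2)c(OCc2ccccc2)c1
A7 | alternative 3 | benzyl 2-(benzyloxy)-4-(hex-2-ynoyloxy)-6-pentylbenzoate | CCCC#CC(=O)Oc1cc(CCCCC)c(C(=O)OCc2ccccc2)c(OCc2ccccc2)c1
A8 | alternative 3 | [(1,3-dimethoxybuta-1,3-dien-1-yl)oxy]trimethylsilane (Brassard diene) | C=C(OC)C=C(OC)O[Si](C)(C)C
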